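**Plan**

1. Serratane numbering is used: rings A/B = C1–C10; ring C (seven-membered) = C8, C9, C11, C12, C13, C14, C27; ring D = C13–C18; ring E = C17–C22; C26 = the OCH2 on C8. Apart from the C26–O/C27 bridge the target is C2-symmetric about the middle of C11–C12, and the ring C-seco intermediates (onocerane skeleton) keep these numbers.
2. Retrosynthesis: (a) cut C8–C27 and C14–O to a C8 spiro-epoxide and an exocyclic C14=C27 alkene, which exposes a C2-symmetric bis-decalin diketone; (b) cut C15–C16 and C17–C22 (twins C6–C7 and C4–C5) to an acyclic bis-epoxide carrying, on each half, an aldehyde enol ether and a methyl ketone enol ether; (c) cut C13–C18 and C9–C10 to digeranyl adipate.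
3. Forward: geraniol and adipoyl chloride are joined; a double Ireland–Claisen rearrangement builds the C8–C14 backbone with both quaternary carbons; rings E/A and then D/B close in one cascade (four rings); ring C and the oxolane bridge close last.
4. Enabling feature: C17 (C5) is a CH between two quaternary carbons, and C16/C15 (C6/C7) are plain CH2 groups next to an oxygenated C14 (C8). C16 can therefore be a transient aldehyde carbon: its enol ether makes C17 the nucleophile for the epoxide carbon C22, and the oxocarbenium ion left at C16 is the electrophile for C15, the α-carbon of a C14 ketone.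
5. Stereochemistry: C18/C13 (C10/C9) come from the chair Claisen rearrangement under a chiral boron controller; C21 (C3) from reagent-controlled epoxidation; C17 (C5) is relayed from these in the cascade; C8 and C14 come from anti opening of the spiro-epoxide and the tethered oxygen.

Key step: step 8

Assumption: the (R,R)-diazaborolidine controller is taken to deliver the enantiomer drawn for 5 and the L-fructose-derived ketone the (S)-epoxides; if the sense of the boron controller is the opposite, its (S,S)-enantiomer is used with no other change.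

Step 1
Reactants: 1 geraniol (2 equiv); 2 adipoyl chloride
Product: 3 digeranyl adipate
Conditions: pyridine, DMAP (cat.), CH2Cl2, 0 → 23 °C
Reagents that add atoms: none
Why: Acylation of the primary allylic alcohol by the diacid chloride (esterification) is routine and installs both allyl ester units at once without forming a stereocentre.

Step 2
Reactants: 3 digeranyl adipate
Product: 5 (2R,5R)-2,5-bis[(3S)-3,7-dimethylocta-1,6-dien-3-yl]hexanedioic acid, via bis(boron ketene acetal) 4 (not isolated)
Conditions: (4R,5R)-2-bromo-1,3-bis[3,5-bis(trifluoromethyl)benzenesulfonyl]-4,5-diphenyl-1,3,2-diazaborolidine (2.4 equiv), i-Pr2NEt, CH2Cl2, −78 → 23 °C; aqueous work-up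
Reagents that add atoms: none
Why: In this enantioselective boron-mediated Ireland–Claisen rearrangement, soft enolisation should give the Z(O) ketene acetal 4, which rearranges through a chair with the methyl of the (E)-allyl terminus axial and the enolate chain equatorial, so that C13–C18 and C9–C10 form with the required relative configuration of quaternary carbon and adjacent methine, the absolute sense coming from the controller and being sharpened by the two-fold reaction.

Step 3
Reactants: 5 (2R,5R)-2,5-bis[(3S)-3,7-dimethylocta-1,6-dien-3-yl]hexanedioic acid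
Product: 7 bis-δ-lactone, via dihydroxy diacid 6 (not isolated)
Conditions: 9-BBN (excess), THF, 0 → 23 °C; NaOH, H2O2, 0 °C; then 1 M HCl, 23 °C
Reagents that add atoms: hydrogen peroxide, OO
Why: Hydroboration–oxidation with the bulky dialkylborane should select the monosubstituted vinyl groups over the trisubstituted alkenes and place oxygen on C16 (C6), after which the δ-hydroxy acids 6 lactonise on acidification with no stereocentre touched.

Step 4
Reactants: 7 bis-δ-lactone
Product: 8 bis-lactol (cyclic hemiketals of the δ-hydroxy methyl ketones)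
Conditions: MeLi (2.2 equiv), THF, −78 °C; aqueous NH4Cl
Reagents that add atoms: methyllithium, [Li]C
Why: Addition of one methyl anion to each lactone at low temperature stops at the tetrahedral alkoxide and so installs C15 (C7) as a methyl ketone masked as its lactol, whose hemiketal centre is of no consequence.

Step 5
Reactants: 8 bis-lactol
Product: 9 bis-epoxy bis-lactol
Conditions: L-fructose-derived Shi ketone (cat.), KHSO5 (as 2KHSO5·KHSO4·K2SO4), K2CO3, Bu4NHSO4, MeCN/CH2(OMe)2, aqueous Na2B4O7 buffer, 0 °C
Reagents that add atoms: potassium peroxymonosulfate, [K+].[O-]S(=O)(=O)OO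
Why: In the Shi asymmetric epoxidation the chiral dioxirane should attack only the two electron-rich trisubstituted alkenes and set C21 (C3) as (S) under reagent control.

Step 6
Reactants: 9 bis-epoxy bis-lactol
Product: 10 bis(1,5-keto aldehyde)
Conditions: Dess–Martin periodinane, NaHCO3, CH2Cl2, 0 → 23 °C
Reagents that add atoms: none
Why: Dess–Martin oxidation acts on the open hydroxy ketone tautomer of each lactol and should give the aldehyde at C16 (C6) under buffered conditions that leave the epoxides and the C13 (C9) centre intact.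

Step 7
Reactants: 10 bis(1,5-keto aldehyde)
Product: 11 tetrakis(silyl enol ether)
Conditions: TBSOTf, Et3N, CH2Cl2, −78 → −40 °C
Reagents that add atoms: tert-butyldimethylsilyl trifluoromethanesulfonate, CC(C)(C)[Si](C)(C)OS(=O)(=O)C(F)(F)F
Why: Soft enolisation with silyl triflate and amine (silyl enol ether formation) passes through no free enolate, so the 1,5-dicarbonyl units cannot close by aldol reaction in base, the aldehyde reacting first and the methyl ketone then towards its unhindered methyl group C15 (C7), while the epoxides are expected to survive at low temperature.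

Step 8
Reactants: 11 tetrakis(silyl enol ether)
Product: 13 tetracyclic bis(β-silyloxy ketone) diol, via bis(silyloxocarbenium) zwitterion 12 (not isolated)
Conditions: MeAlCl2 (5 equiv), CH2Cl2, −94 → −78 °C; aqueous NaHCO3
Reagents that add atoms: none
Why: Proposed new method: MeAlCl2 should open each trisubstituted epoxide at its tertiary carbon C22 (C4) under attack of C17 (C5) of the aldehyde-derived enol silyl ether, which closes ring E (ring A) and turns C16 (C6) into a silyloxocarbenium ion (12); this ion lies 1,3 to the ketone-derived enol silyl ether and is captured by its carbon C15 (C7) in an intramolecular Mukaiyama aldol addition that forms the C15–C16 (C6–C7) bond and closes ring D (ring B). The closest known reaction types are the Lewis acid epoxy-polyene cyclisation terminated by a silyl enol ether and the intramolecular Mukaiyama aldol addition to a silyl-activated aldehyde; new is their relay, in which the first enol ether is both the terminator of the epoxide opening and the source of the electrophile for the second. Ring E closes through a chair in the 6-endo mode with respect to the epoxide (6-exo with respect to the enol ether C=C), and ring D closes 6-(enolendo)-exo-trig through a chair fused trans to the first. C21 (C3) keeps the epoxide configuration with its oxygen equatorial, and C17 (C5) is controlled by the C18 (C10) quaternary centre: in the chair the C18 methyl is axial and eclipses the enol ether C=C, so C16 becomes equatorial and H17 anti to the methyl (trans ring fusion), though the preference over the other rotamer may be small; C16 (C6) forms as a mixture that step 9 erases. The step needs six-membered closure by C17 to outrun hydride shift of the activated epoxide and attack by the remote C15 enol ether (eight-membered ring), which the high π-nucleophilicity of the aldehyde enol ether, the chair geometry and the low temperature should secure.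

Step 9
Reactants: 13 tetracyclic bis(β-silyloxy ketone) diol
Product: 14 bis-enone diol
Conditions: TsOH·H2O (cat.), benzene, 60 °C
Reagents that add atoms: none
Why: Acid-catalysed β-elimination of silanol from the β-silyloxy ketones (aldol dehydration) should give the conjugated enones and remove the C16 (C6) oxygen and its stereocentre, while C13 (C9), α to the ketone, can only settle in the equatorial, required configuration.

Step 10
Reactants: 14 bis-enone diol
Product: 15 diketone diol
Conditions: H2 (1 atm), Pd/C, EtOAc, 23 °C
Reagents that add atoms: none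
Why: Catalytic hydrogenation of the disubstituted enone C=C bonds creates no stereocentre and returns C15/C16 (C6/C7) as methylene groups.

Step 11
Reactants: 15 diketone diol
Product: 16 bis(silyl ether) diketone
Conditions: TBSOTf, 2,6-lutidine, CH2Cl2, −78 → 0 °C
Reagents that add atoms: tert-butyldimethylsilyl trifluoromethanesulfonate, CC(C)(C)[Si](C)(C)OS(=O)(=O)C(F)(F)F
Why: Silylation (protection) of the two hindered equatorial alcohols keeps free hydroxyl groups away from the ylides and the Lewis acid of the next three steps and touches no stereocentre.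

Step 12
Reactants: 16 bis(silyl ether) diketone
Product: 17 mono-methylene ketone
Conditions: Ph3PCH3Br, KN(SiMe3)2 (1.0 equiv of ylide), THF, 0 → 23 °C
Reagents that add atoms: methyltriphenylphosphonium bromide, C[P+](c1ccccc1)(c1ccccc1)c1ccccc1.[Br-]
Why: In this Wittig methylenation the two ketones are related by the C2 axis, so mono-olefination gives a single compound (the C14=C27 alkene) beside separable diketone, which is returned to the step, and bis-alkene.

Step 13
Reactants: 17 mono-methylene ketone
Product: 18 spiro-epoxide alkene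
Conditions: Me3S(O)I, NaH, DMSO/THF, 23 → 50 °C
Reagents that add atoms: trimethylsulfoxonium iodide, C[S+](C)(C)=O.[I-]
Why: In the Corey–Chaykovsky epoxidation the sulfoxonium ylide adds reversibly and should close from the equatorial (α) side of the C8 ketone, away from the axial C10 methyl, so that the new CH2 (C26) is equatorial and the oxygen axial (β).

Step 14
Reactants: 18 spiro-epoxide alkene
Product: 20 bis(silyl ether) of the target, via C14 carbocation zwitterion 19 (not isolated)
Conditions: BF3·OEt2 (0.2 equiv), CH2Cl2, −78 °C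
Reagents that add atoms: none
Why: In this Lewis acid epoxide–alkene cyclisation (cation–olefin cyclisation with internal oxygen capture) the terminal carbon C27 of the exocyclic alkene should attack C8 anti to the departing oxygen and close the seven-membered ring C, which sets C8 by inversion and swings C26 axial, and the C26 oxygen, now held over the β face of the tertiary C14 cation 19, closes the oxolane and sets C14.

Step 15
Reactants: 20 bis(silyl ether) of the target
Product: 21 14β,26-epoxyserratane-3β,21α-diol (target)
Conditions: Bu4NF, THF, 60 °C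
Reagents that add atoms: none
Why: Fluoride-mediated cleavage of the two hindered silyl ethers (deprotection) should leave the ether bridge and all stereocentres untouched.

**Compound list**

1 | geraniol, (2E)-3,7-dimethylocta-2,6-dien-1-ol | CC(C)=CCC/C(C)=C/CO | starting material
2 | adipoyl chloride (hexanedioyl dichloride) | ClC(=O)CCCCC(Cl)=O | starting material
3 | digeranyl adipate, bis[(2E)-3,7-dimethylocta-2,6-dien-1-yl] hexanedioate | CC(C)=CCC/C(C)=C/COC(=O)CCCCC(=O)OC/C=C(\C)CCC=C(C)C | intermediate
4 | bis(boron ketene acetal) of 3: both ester units as Z(O) O-boryl ketene acetals of the (4R,5R)-1,3-bis[3,5-bis(trifluoromethyl)benzenesulfonyl]-4,5-diphenyl-1,3,2-diazaborolidin-2-yl group | C(/C=C(\OB1N(S(=O)(=O)c3cc(cc(c3)C(F)(F)F)C(F)(F)F)[C@H](c2ccccc2)[C@@H](c2ccccc2)N1S(=O)(=O)c2cc(cc(c2)C(F)(F)F)C(F)(F)F)OC/C=C(\C)CCC=C(C)C)C/C=C(\OB1N(S(=O)(=O)c3cc(cc(c3)C(F)(F)F)C(F)(F)F)[C@H](c2ccccc2)[C@@H](c2ccccc2)N1S(=O)(=O)c2cc(cc(c2)C(F)(F)F)C(F)(F)F)OC/C=C(\C)CCC=C(C)C | intermediate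
5 | (2R,5R)-2,5-bis[(3S)-3,7-dimethylocta-1,6-dien-3-yl]hexanedioic acid | C([C@@H](C(O)=O)[C@](C)(C=C)CCC=C(C)C)C[C@@H](C(O)=O)[C@](C)(C=C)CCC=C(C)C | intermediate
6 | dihydroxy diacid: 5 with both vinyl groups converted into 2-hydroxyethyl groups | C([C@@H](C(O)=O)[C@](C)(CCO)CCC=C(C)C)C[C@@H](C(O)=O)[C@](C)(CCO)CCC=C(C)C | intermediate
7 | bis-δ-lactone: 3,3'-(ethane-1,2-diyl)bis[4-methyl-4-(4-methylpent-3-en-1-yl)oxan-2-one], C2-symmetric | C([C@H]1C(=O)OCC[C@]1(C)CCC=C(C)C)C[C@H]1C(=O)OCC[C@]1(C)CCC=C(C)C | intermediate
8 | bis-lactol: 7 with each lactone carbonyl converted into C(CH3)(OH), anomer mixture | C([C@H]1C(C)(O)OCC[C@]1(C)CCC=C(C)C)C[C@H]1C(C)(O)OCC[C@]1(C)CCC=C(C)C | intermediate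
9 | bis-epoxy bis-lactol: 8 with both side-chain alkenes as (S)-3,3-dimethyloxiranes | C([C@H]1C(C)(O)OCC[C@]1(C)CC[C@@H]2OC2(C)C)C[C@H]1C(C)(O)OCC[C@]1(C)CC[C@@H]2OC2(C)C | intermediate
10 | bis(1,5-keto aldehyde): octane-2,7-dione bearing at C3 and C6 a 5-[(2S)-3,3-dimethyloxiran-2-yl]-3-methyl-1-oxopentan-3-yl group | C([C@@H](C(C)=O)[C@](C)(CC=O)CC[C@@H]1OC1(C)C)C[C@@H](C(C)=O)[C@](C)(CC=O)CC[C@@H]1OC1(C)C | intermediate
11 | tetrakis(silyl enol ether): 10 with both aldehydes as CH=CH–OTBS (E/Z mixture) and both methyl ketones as C(OTBS)=CH2 | C([C@@H](C(=C)O[Si](C)(C)C(C)(C)C)[C@](C)(C=CO[Si](C)(C)C(C)(C)C)CC[C@@H]1OC1(C)C)C[C@@H](C(=C)O[Si](C)(C)C(C)(C)C)[C@](C)(C=CO[Si](C)(C)C(C)(C)C)CC[C@@H]1OC1(C)C | intermediate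
12 | bis(silyloxocarbenium) zwitterion: rings E and A closed, C21/C3 aluminate alkoxides, C16/C6 as CH=O(+)–TBS, ketone enol ethers still open | C([C@@H](C(=C)O[Si](C)(C)C(C)(C)C)[C@@]1(C)CC[C@H](O[Al-](C)(Cl)Cl)C(C)(C)[C@@H]1C=[O+][Si](C)(C)C(C)(C)C)C[C@@H](C(=C)O[Si](C)(C)C(C)(C)C)[C@@]1(C)CC[C@H](O[Al-](C)(Cl)Cl)C(C)(C)[C@@H]1C=[O+][Si](C)(C)C(C)(C)C | intermediate
13 | tetracyclic bis(β-silyloxy ketone) diol: 6,16-bis(TBSO)-3β,21α-dihydroxy-26,27-dinoronocerane-8,14-dione (trans-fused decalins, C6/C16 epimer mixture) | C([C@H]1C(=O)CC(O[Si](C)(C)C(C)(C)C)[C@H]2C(C)(C)[C@@H](O)CC[C@]12C)C[C@H]1C(=O)CC(O[Si](C)(C)C(C)(C)C)[C@H]2C(C)(C)[C@@H](O)CC[C@]12C | intermediate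
14 | bis-enone diol: 3β,21α-dihydroxy-26,27-dinoronocera-6,15-diene-8,14-dione | C([C@H]1C(=O)C=C[C@H]2C(C)(C)[C@@H](O)CC[C@]12C)C[C@H]1C(=O)C=C[C@H]2C(C)(C)[C@@H](O)CC[C@]12C | intermediate
15 | diketone diol: 3β,21α-dihydroxy-26,27-dinoronocerane-8,14-dione | C([C@H]1C(=O)CC[C@H]2C(C)(C)[C@@H](O)CC[C@]12C)C[C@H]1C(=O)CC[C@H]2C(C)(C)[C@@H](O)CC[C@]12C | intermediate
16 | bis(silyl ether) diketone: 3β,21α-bis(TBSO)-26,27-dinoronocerane-8,14-dione | C([C@H]1C(=O)CC[C@H]2C(C)(C)[C@@H](O[Si](C)(C)C(C)(C)C)CC[C@]12C)C[C@H]1C(=O)CC[C@H]2C(C)(C)[C@@H](O[Si](C)(C)C(C)(C)C)CC[C@]12C | intermediate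
17 | mono-methylene ketone: 3β,21α-bis(TBSO)-26-noronocer-14(27)-en-8-one | C([C@H]1C(=C)CC[C@H]2C(C)(C)[C@@H](O[Si](C)(C)C(C)(C)C)CC[C@]12C)C[C@H]1C(=O)CC[C@H]2C(C)(C)[C@@H](O[Si](C)(C)C(C)(C)C)CC[C@]12C | intermediate
18 | spiro-epoxide alkene: 8β,26-epoxy-3β,21α-bis(TBSO)onocer-14(27)-ene (oxygen axial on C8, C26 equatorial) | C([C@H]1C(=C)CC[C@H]2C(C)(C)[C@@H](O[Si](C)(C)C(C)(C)C)CC[C@]12C)C[C@H]1[C@]3(CO3)CC[C@H]2C(C)(C)[C@@H](O[Si](C)(C)C(C)(C)C)CC[C@]12C | intermediate
19 | C14 carbocation zwitterion: ring C closed (C8–C27), C26–O–BF3(−), cation at C14 | CC1(C)[C@@H](O[Si](C)(C)C(C)(C)C)CC[C@@]2(C)[C@H]1CC[C@@]1(CO[B-](F)(F)F)C[C+]3CC[C@H]4C(C)(C)[C@@H](O[Si](C)(C)C(C)(C)C)CC[C@]4(C)[C@H]3CC[C@@H]12 | intermediate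
20 | 14β,26-epoxyserratane-3β,21α-diol bis(tert-butyldimethylsilyl ether) | CC1(C)[C@@H](O[Si](C)(C)C(C)(C)C)CC[C@@]2(C)[C@H]1CC[C@]13CO[C@@]4(CC[C@H]5C(C)(C)[C@@H](O[Si](C)(C)C(C)(C)C)CC[C@]5(C)[C@H]4CC[C@@H]12)C3 | intermediate
21 | 14β,26-epoxyserratane-3β,21α-diol (CNP0223111.1) | CC1(C)[C@@H](O)CC[C@@]2(C)[C@H]1CC[C@]13CO[C@@]4(CC[C@H]5C(C)(C)[C@@H](O)CC[C@]5(C)[C@H]4CC[C@@H]12)C3 | target

**Step count and risks**

Total step count: 15. Longest linear sequence: 15 steps (1 and 2 to 21).

Step 8 is the riskiest. The relay may stop after the first ring, the activated epoxide may rearrange by hydride shift before C17 attacks, or the other enol ether rotamer may react and give a cis ring fusion. The fallback separates the two ring closures and makes the C15–C16 bond by a base-mediated aldol condensation. It sets out from 10. One equivalent of TBSOTf per aldehyde (Et3N, CH2Cl2, −78 °C) should silylate only the aldehydes and give the bis(aldehyde enol silyl ether) bis(methyl ketone) F1. MeAlCl2 in CH2Cl2 at −78 °C then closes only rings E and A, an epoxide opening terminated by a silyl enol ether, to the bis(hydroxy aldehyde) F2. KOH in MeOH closes rings D and B by intramolecular aldol condensation; the aldehyde α-centre C17 (C5) can equilibrate under these conditions before the irreversible dehydration. The route is rejoined at 14.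

Step 14 is the second risk. The C8 cation may lose a proton or undergo a 1,2-hydride shift to the aldehyde (Meinwald rearrangement) before the seven-membered ring closes. The fallback replaces the cationic ring closure by a radical one and sets out from 18. Cp2TiCl (from Cp2TiCl2 and Mn, THF) opens the spiro-epoxide homolytically to the tertiary C8 radical, which should add in the 7-endo mode to the terminal carbon C27 of the exocyclic alkene. The C14 radical is trapped by a second Cp2TiCl and loses a β-hydrogen to give the 26-hydroxyserrat-14-ene bis(silyl ether) F3. Camphorsulfonic acid (cat., CH2Cl2) then adds the C26 hydroxyl across the trisubstituted alkene (Markovnikov hydroalkoxylation), which rejoins the route at 20.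

Step 2 is the third risk. Incomplete facial control in one of the two rearrangements, or erosion of the enolate geometry, would give the meso diacid and C13 epimers that are hard to remove. The fallback replaces reagent control by resolution and sets out from 3. LiN(i-Pr)2 and Me3SiCl in THF/DMPU (−78 → 60 °C; Ireland–Claisen rearrangement through the Z silyl ketene acetal) should give the diacid stereoisomer mixture F4, with the right relative configuration in each half but as racemic C2 and meso forms. Salt formation with an enantiopure amine found by screening, drawn here for 1-phenylethylamine, and crystallisation give the bis(ammonium) salt F5 of the required enantiomer. Acidification returns 5.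

Further compounds
F1 | step 8 | bis(aldehyde enol silyl ether) bis(methyl ketone) bis-epoxide | C([C@@H](C(C)=O)[C@](C)(C=CO[Si](C)(C)C(C)(C)C)CC[C@@H]1OC1(C)C)C[C@@H](C(C)=O)[C@](C)(C=CO[Si](C)(C)C(C)(C)C)CC[C@@H]1OC1(C)C
F2 | step 8 | bis(hydroxy aldehyde): rings E and A closed, formyl on C17/C5, acetyl on C13/C9 | C([C@@H](C(C)=O)[C@@]1(C)CC[C@H](O)C(C)(C)[C@@H]1C=O)C[C@@H](C(C)=O)[C@@]1(C)CC[C@H](O)C(C)(C)[C@@H]1C=O
F3 | step 14 | 3β,21α-bis(tert-butyldimethylsilyloxy)serrat-14-en-26-ol | CC1(C)[C@@H](O[Si](C)(C)C(C)(C)C)CC[C@@]2(C)[C@H]1CC[C@@]1(CO)CC3=CC[C@H]4C(C)(C)[C@@H](O[Si](C)(C)C(C)(C)C)CC[C@]4(C)[C@H]3CC[C@@H]12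
F4 | step 2 | 2,5-bis(3,7-dimethylocta-1,6-dien-3-yl)hexanedioic acid, racemic C2 and meso forms | OC(=O)C(CCC(C(O)=O)C(C)(C=C)CCC=C(C)C)C(C)(C=C)CCC=C(C)C
F5 | step 2 | bis(1-phenylethylammonium) salt of 5 (the structure does not show the hand of the enantiopure amine) | C([C@@H](C([O-])=O)[C@](C)(C=C)CCC=C(C)C)C[C@@H](C([O-])=O)[C@](C)(C=C)CCC=C(C)C.CC([NH3+])c1ccccc1.CC([NH3+])c1ccccc1
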